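**Retrosynthetic overview**

1. Last moves: hydrogenolysis of six O-benzyl groups, preceded by esterification of the free C3–OH with tri-O-benzylgallic acid; until then the C3 oxygen is carried as a MOM acetal.
2. Ring C is cut at two bonds made in one operation: the aryl ether bond O1–C8a and the C2–C1′ bond to ring B. This leads back to an (R)-α-(methoxymethoxy) aldehyde carrying ring A with fluorine on the future C8a, and to the ring-B Grignard reagent; the aldehyde oxygen becomes O1.
3. Enabling feature: ring A is 1,3,5-trioxygenated, so C8a is meta to both C5–O and C7–O. A C8a–F bond therefore receives no resonance donation and the anionic adduct is stabilised inductively; C8a lies six atoms from the C2 oxygen (6-exo); the vicinal C2–O/C3–O pair lets the C3 acetal oxygen steer C2 through a magnesium chelate.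
4. The aldehyde comes from 1,3-bis(benzyloxy)-5-fluorobenzene (metalation between F and OBn) and methyl (R)-glycidate, which supplies C2, C3, C4 and the C3 stereocenter.
5. Ring order: rings A, B and the galloyl ring are bought as arenes; ring C is the only ring formed, in step 6.

Key step: step 6

Remark on the chemistry: the SMILES is read as (2R,3R), 2,3-cis (epicatechin series), with ring B = 3-hydroxy-4-methoxyphenyl. Closure through the O–aryl bond retains both sp3 centres, so the open chain required is the (1R,2R) syn 1,2-dioxygenated propane.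

**Route**

Step 1
Reactants: 1 1,3,5-trifluorobenzene
Product: 3 1,3-bis(benzyloxy)-5-fluorobenzene, via monobenzyl ether 2 (not isolated)
Conditions: BnOH (2.1 equiv), NaH (2.2 equiv), NMP, 0 → 100 °C
Reagents that add atoms: benzyl alcohol, OCc1ccccc1
Why: Twofold SNAr substitution of fluoride by sodium benzyloxide on a ring activated by its meta fluorines, which should stop after the second exchange because each benzyloxy group that replaces a fluorine lowers the reactivity of the remaining C–F bond.

Step 2
Reactants: 3 1,3-bis(benzyloxy)-5-fluorobenzene; 4 methyl (2R)-oxirane-2-carboxylate (methyl (R)-glycidate)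
Product: 7 methyl (2R)-3-[2,4-bis(benzyloxy)-6-fluorophenyl]-2-hydroxypropanoate, via aryllithium 5 (not isolated), via arylmagnesium bromide 6 (not isolated)
Conditions: n-BuLi, THF, −78 °C; MgBr2·OEt2, −78 °C; CuBr·SMe2 (10 mol %), 4, −78 → −20 °C; then H2O
Reagents that add atoms: none
Why: Directed ortho-lithiation at the ring position flanked by fluorine and benzyloxy (the most acidic C–H), transmetalation to the Grignard reagent (slower than the lithium compound to lose fluoride) and copper-catalysed SN2 opening of the glycidic ester at its unsubstituted C3 (the regiochemistry known for organocopper reagents and glycidates) should give the α-hydroxy ester; the stereocenter of 4 is not touched and becomes C3 of the target.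

Step 3
Reactants: 7 methyl (2R)-3-[2,4-bis(benzyloxy)-6-fluorophenyl]-2-hydroxypropanoate
Product: 8 methyl (2R)-3-[2,4-bis(benzyloxy)-6-fluorophenyl]-2-(methoxymethoxy)propanoate
Conditions: MOMCl, i-Pr2NEt, CH2Cl2, 0 °C → rt
Reagents that add atoms: chloromethyl methyl ether, COCCl
Why: Standard O-alkylation of a secondary alcohol with a chloromethyl ether (MOM acetal formation) under amine base, which caps the C3 oxygen with a base-stable, non-migrating and chelating group without touching the α-stereocenter.

Step 4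
Reactants: 8 methyl (2R)-3-[2,4-bis(benzyloxy)-6-fluorophenyl]-2-(methoxymethoxy)propanoate
Product: 9 (2R)-3-[2,4-bis(benzyloxy)-6-fluorophenyl]-2-(methoxymethoxy)propanal
Conditions: i-Bu2AlH (1.1 equiv), CH2Cl2, −78 °C; aq. potassium sodium tartrate work-up; used crude
Reagents that add atoms: none
Why: Partial reduction of an α-alkoxy ester to the aldehyde with i-Bu2AlH at −78 °C, a standard transformation in which the benzyl ethers, the acetal and the aryl fluoride are inert and the α-stereocenter should be kept if the aldehyde is used without chromatography.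

Step 5
Reactants: 10 5-bromo-2-methoxyphenol
Product: 11 2-(benzyloxy)-4-bromo-1-methoxybenzene
Conditions: BnBr, K2CO3, DMF, rt
Reagents that add atoms: benzyl bromide, BrCc1ccccc1
Why: Williamson ether synthesis on a phenol, which protects the ring-B hydroxyl as a benzyl ether that is inert to magnesium insertion and is removed in the last step.

Step 6
Reactants: 9 (2R)-3-[2,4-bis(benzyloxy)-6-fluorophenyl]-2-(methoxymethoxy)propanal; 11 2-(benzyloxy)-4-bromo-1-methoxybenzene
Product: 15 (2R,3R)-5,7-bis(benzyloxy)-2-[3-(benzyloxy)-4-methoxyphenyl]-3-(methoxymethoxy)-3,4-dihydro-2H-chromene, via arylmagnesium bromide 12 (not isolated), via bromomagnesium alkoxide 13 (not isolated), via potassium alkoxide 14 (not isolated)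
Conditions: 11, Mg, THF, rt (gives 12); 9, toluene/Et2O, −78 °C, add 12; then t-BuOK (2 equiv), DMPU, rt → 60 °C; then H2O
Reagents that add atoms: none
Why: Grignard reagent 12 adds to the aldehyde of 9 held in a five-membered magnesium chelate between the carbonyl oxygen and the C3 acetal oxygen (Cram-chelate addition to an α-alkoxy aldehyde), the aryl group entering from the face of the small C3–H, so the new C2 stereocenter is set as (1R) by 1,2-chelation control from the (2R) centre that came from 4, giving the syn alkoxide 13. Exchange of magnesium for potassium with t-BuOK in a dipolar aprotic medium gives 14, whose alkoxide oxygen attacks the fluorine-bearing ring carbon in an intramolecular SNAr reaction (addition to an anionic Meisenheimer adduct, then loss of fluoride); the closest known reaction types are the tandem Grignard addition–SNAr cyclisation of ortho-fluoroaryl carbonyl compounds and the alkoxide SNAr closure of the pyran ring of flavan-3-ols onto 3,5-dialkoxyfluoroarenes. Ring C closes in a 6-exo mode through the O–aryl bond with retention at both sp3 centres, so the syn open chain maps onto the 2,3-cis flavan. The step needs syn over anti addition (secured by the bidentate MOM oxygen and a weakly coordinating solvent), arylation only of the benzylic oxygen (the C3 oxygen is capped as an acetal that cannot migrate) and a reactive C–F bond (fluorine is meta to both benzyloxy groups, which do not donate into the anionic adduct).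

Step 7
Reactants: 15 (2R,3R)-5,7-bis(benzyloxy)-2-[3-(benzyloxy)-4-methoxyphenyl]-3-(methoxymethoxy)-3,4-dihydro-2H-chromene
Product: 16 (2R,3R)-5,7-bis(benzyloxy)-2-[3-(benzyloxy)-4-methoxyphenyl]-3,4-dihydro-2H-chromen-3-ol
Conditions: conc. HCl (cat.), MeOH/THF, 40 °C
Reagents that add atoms: none
Why: Acid-catalysed transacetalisation of the MOM ether to methanol, mild enough that the benzyl ethers and the cyclic benzylic ether at C2 should stay intact; no stereocenter is involved.

Step 8
Reactants: 16 (2R,3R)-5,7-bis(benzyloxy)-2-[3-(benzyloxy)-4-methoxyphenyl]-3,4-dihydro-2H-chromen-3-ol; 17 3,4,5-tris(benzyloxy)benzoic acid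
Product: 18 (2R,3R)-5,7-bis(benzyloxy)-2-[3-(benzyloxy)-4-methoxyphenyl]-3,4-dihydro-2H-chromen-3-yl 3,4,5-tris(benzyloxy)benzoate
Conditions: DCC, DMAP (cat.), CH2Cl2, rt
Reagents that add atoms: none
Why: Steglich esterification (carbodiimide activation, acyl transfer by DMAP) of the hindered axial C3 hydroxyl, which reacts at oxygen with retention at C3.

Step 9
Reactants: 18 (2R,3R)-5,7-bis(benzyloxy)-2-[3-(benzyloxy)-4-methoxyphenyl]-3,4-dihydro-2H-chromen-3-yl 3,4,5-tris(benzyloxy)benzoate
Product: 19 4′-O-methylepicatechin 3-O-gallate, (2R,3R)-5,7-dihydroxy-2-(3-hydroxy-4-methoxyphenyl)-3,4-dihydro-2H-chromen-3-yl 3,4,5-trihydroxybenzoate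
Conditions: H2 (1 atm), Pd(OH)2/C, THF/MeOH, rt
Reagents that add atoms: none
Why: Hydrogenolysis of the six O-benzyl ethers over Pd(OH)2/C under neutral conditions, which should leave the methyl ether, the gallate ester and the ring C2–O bond untouched and so release the target without affecting C2 or C3.

**Compound list**

1 | 1,3,5-trifluorobenzene | Fc1cc(F)cc(F)c1 | starting material
2 | 1-(benzyloxy)-3,5-difluorobenzene | Fc1cc(F)cc(OCc2ccccc2)c1 | intermediate
3 | 1,3-bis(benzyloxy)-5-fluorobenzene | Fc1cc(OCc2ccccc2)cc(OCc2ccccc2)c1 | intermediate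
4 | methyl (2R)-oxirane-2-carboxylate | COC(=O)[C@H]1CO1 | starting material
5 | [2,4-bis(benzyloxy)-6-fluorophenyl]lithium | [Li]c1c(F)cc(OCc2ccccc2)cc1OCc1ccccc1 | intermediate
6 | [2,4-bis(benzyloxy)-6-fluorophenyl]magnesium bromide | Br[Mg]c1c(F)cc(OCc2ccccc2)cc1OCc1ccccc1 | intermediate
7 | methyl (2R)-3-[2,4-bis(benzyloxy)-6-fluorophenyl]-2-hydroxypropanoate | COC(=O)[C@H](O)Cc1c(F)cc(OCc2ccccc2)cc1OCc1ccccc1 | intermediate
8 | methyl (2R)-3-[2,4-bis(benzyloxy)-6-fluorophenyl]-2-(methoxymethoxy)propanoate | COC(=O)[C@H](OCOC)Cc1c(F)cc(OCc2ccccc2)cc1OCc1ccccc1 | intermediate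
9 | (2R)-3-[2,4-bis(benzyloxy)-6-fluorophenyl]-2-(methoxymethoxy)propanal | O=C[C@H](OCOC)Cc1c(F)cc(OCc2ccccc2)cc1OCc1ccccc1 | intermediate
10 | 5-bromo-2-methoxyphenol | COc1ccc(Br)cc1O | starting material
11 | 2-(benzyloxy)-4-bromo-1-methoxybenzene | COc1ccc(Br)cc1OCc1ccccc1 | intermediate
12 | [3-(benzyloxy)-4-methoxyphenyl]magnesium bromide | COc1ccc([Mg]Br)cc1OCc1ccccc1 | intermediate
13 | bromomagnesium (1R,2R)-3-[2,4-bis(benzyloxy)-6-fluorophenyl]-1-[3-(benzyloxy)-4-methoxyphenyl]-2-(methoxymethoxy)propan-1-olate | COc1ccc([C@@H](O[Mg]Br)[C@H](OCOC)Cc2c(F)cc(OCc3ccccc3)cc2OCc2ccccc2)cc1OCc1ccccc1 | intermediate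
14 | potassium (1R,2R)-3-[2,4-bis(benzyloxy)-6-fluorophenyl]-1-[3-(benzyloxy)-4-methoxyphenyl]-2-(methoxymethoxy)propan-1-olate | COc1ccc([C@@H]([O-])[C@H](OCOC)Cc2c(F)cc(OCc3ccccc3)cc2OCc2ccccc2)cc1OCc1ccccc1.[K+] | intermediate
15 | (2R,3R)-5,7-bis(benzyloxy)-2-[3-(benzyloxy)-4-methoxyphenyl]-3-(methoxymethoxy)-3,4-dihydro-2H-chromene | COc1ccc([C@H]2Oc3cc(OCc4ccccc4)cc(OCc4ccccc4)c3C[C@H]2OCOC)cc1OCc1ccccc1 | intermediate
16 | (2R,3R)-5,7-bis(benzyloxy)-2-[3-(benzyloxy)-4-methoxyphenyl]-3,4-dihydro-2H-chromen-3-ol | COc1ccc([C@H]2Oc3cc(OCc4ccccc4)cc(OCc4ccccc4)c3C[C@H]2O)cc1OCc1ccccc1 | intermediate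
17 | 3,4,5-tris(benzyloxy)benzoic acid | OC(=O)c1cc(OCc2ccccc2)c(OCc2ccccc2)c(OCc2ccccc2)c1 | starting material
18 | (2R,3R)-5,7-bis(benzyloxy)-2-[3-(benzyloxy)-4-methoxyphenyl]-3,4-dihydro-2H-chromen-3-yl 3,4,5-tris(benzyloxy)benzoate | COc1ccc([C@H]2Oc3cc(OCc4ccccc4)cc(OCc4ccccc4)c3C[C@H]2OC(=O)c2cc(OCc3ccccc3)c(OCc3ccccc3)c(OCc3ccccc3)c2)cc1OCc1ccccc1 | intermediate
19 | 4′-O-methylepicatechin 3-O-gallate | COc1ccc([C@H]2Oc3cc(O)cc(O)c3C[C@H]2OC(=O)c2cc(O)c(O)c(O)c2)cc1O | target

**Step count and risks**

Total step count: 9. Longest linear sequence: 8 steps (steps 1, 2, 3, 4, 6, 7, 8, 9); step 5 is a one-step side branch.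

Steps most likely to fail:

Step 6. Risk: erosion of chelation control (poor facial selectivity in the aryl addition), or an incomplete magnesium-to-potassium exchange so that the alkoxide does not cyclise. Fallback: set C2 by catalyst control and close the ring in a separate operation. It sets out from 9: plain addition of 12 in THF and aqueous quench gives the C1-epimeric carbinols (2R)-3-[2,4-bis(benzyloxy)-6-fluorophenyl]-1-[3-(benzyloxy)-4-methoxyphenyl]-2-(methoxymethoxy)propan-1-ol F1. Dess–Martin oxidation of the mixture gives the aryl ketone (2R)-3-[2,4-bis(benzyloxy)-6-fluorophenyl]-1-[3-(benzyloxy)-4-methoxyphenyl]-2-(methoxymethoxy)propan-1-one F2. Transfer hydrogenation with RuCl(p-cymene)[(S,S)-TsDPEN] in HCO2H/Et3N should then give, under catalyst control, (1R,2R)-3-[2,4-bis(benzyloxy)-6-fluorophenyl]-1-[3-(benzyloxy)-4-methoxyphenyl]-2-(methoxymethoxy)propan-1-ol F3. Treatment with KH in DMF at 0 °C → rt closes ring C by the same SNAr event, and the route is rejoined at 15.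

Step 2. Risk: loss of fluoride from the ortho-fluoro organometallic on warming (aryne formation), attack of the aryl nucleophile at the ester instead of the epoxide, or slow copper-mediated transfer of the doubly ortho-substituted aryl group. Fallback: use an epoxide without an ester and adjust the oxidation level afterwards. It sets out from 3: lithiation to 5 as before, then BF3·OEt2-promoted opening of commercial (R)-tert-butyldimethyl(oxiran-2-ylmethoxy)silane at −78 °C should give (2R)-1-[2,4-bis(benzyloxy)-6-fluorophenyl]-3-[(tert-butyldimethylsilyl)oxy]propan-2-ol F4. MOMCl/i-Pr2NEt gives tert-butyl{(2R)-3-[2,4-bis(benzyloxy)-6-fluorophenyl]-2-(methoxymethoxy)propoxy}dimethylsilane F5. Bu4NF in THF gives (2R)-3-[2,4-bis(benzyloxy)-6-fluorophenyl]-2-(methoxymethoxy)propan-1-ol F6. Dess–Martin oxidation rejoins the route at 9.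

Step 4. Risk: over-reduction past the aldehyde stage and loss of configurational integrity at the α-carbon during work-up. Fallback: reduce an N-methoxy-N-methylamide instead of the ester. It sets out from 8: MeNHOMe·HCl and i-PrMgCl in THF at −20 °C give (2R)-3-[2,4-bis(benzyloxy)-6-fluorophenyl]-N-methoxy-2-(methoxymethoxy)-N-methylpropanamide F7, whose reduction with LiAlH4 in THF at −78 °C stops at the aldehyde and rejoins the route at 9.

**Further compounds**

F1 | step 6 | (2R)-3-[2,4-bis(benzyloxy)-6-fluorophenyl]-1-[3-(benzyloxy)-4-methoxyphenyl]-2-(methoxymethoxy)propan-1-ol, mixture of C1 epimers | COc1ccc(C(O)[C@H](OCOC)Cc2c(F)cc(OCc3ccccc3)cc2OCc2ccccc2)cc1OCc1ccccc1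
F2 | step 6 | (2R)-3-[2,4-bis(benzyloxy)-6-fluorophenyl]-1-[3-(benzyloxy)-4-methoxyphenyl]-2-(methoxymethoxy)propan-1-one | COc1ccc(C(=O)[C@H](OCOC)Cc2c(F)cc(OCc3ccccc3)cc2OCc2ccccc2)cc1OCc1ccccc1
F3 | step 6 | (1R,2R)-3-[2,4-bis(benzyloxy)-6-fluorophenyl]-1-[3-(benzyloxy)-4-methoxyphenyl]-2-(methoxymethoxy)propan-1-ol | COc1ccc([C@@H](O)[C@H](OCOC)Cc2c(F)cc(OCc3ccccc3)cc2OCc2ccccc2)cc1OCc1ccccc1
F4 | step 2 | (2R)-1-[2,4-bis(benzyloxy)-6-fluorophenyl]-3-[(tert-butyldimethylsilyl)oxy]propan-2-ol | CC(C)(C)[Si](C)(C)OC[C@H](O)Cc1c(F)cc(OCc2ccccc2)cc1OCc1ccccc1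
F5 | step 2 | tert-butyl{(2R)-3-[2,4-bis(benzyloxy)-6-fluorophenyl]-2-(methoxymethoxy)propoxy}dimethylsilane | CC(C)(C)[Si](C)(C)OC[C@H](OCOC)Cc1c(F)cc(OCc2ccccc2)cc1OCc1ccccc1
F6 | step 2 | (2R)-3-[2,4-bis(benzyloxy)-6-fluorophenyl]-2-(methoxymethoxy)propan-1-ol | OC[C@H](OCOC)Cc1c(F)cc(OCc2ccccc2)cc1OCc1ccccc1
F7 | step 4 | (2R)-3-[2,4-bis(benzyloxy)-6-fluorophenyl]-N-methoxy-2-(methoxymethoxy)-N-methylpropanamide | CON(C)C(=O)[C@H](OCOC)Cc1c(F)cc(OCc2ccccc2)cc1OCc1ccccc1
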